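## Structural features

The target has three rings: benzene ring A, with a methoxy group at C7 and a 3-hydroxypropyl chain at C5; dihydrofuran ring B (O1, C2, C3, C3a, C7a) fused to it; and cyclohexane ring C, attached to C2 through the single bond C2–C1'. Ring B holds two adjacent stereocentres, C2 (S) and C3 (R, bearing CH2OH), trans to each other. C2 is bonded directly to the quaternary carbinol C1' (S), so three stereocentres stand in a row. Ring C carries two more, C3' (OH, S) and C4' (OMe, S), trans to each other, with the C3' hydroxyl cis to the C1' hydroxyl. The fragile points are the tertiary alcohol at C1' (ionisation or elimination in strong acid), the electron-rich ring A (oxidants), C3 once it carries a carbonyl group (epimerisation), and three free hydroxyl groups that call for sparing use of protection. The real difficulty is C1': it is fully substituted, its two ring arms C2' and C6' first differ two and three bonds away at C3' and C4', and its configuration must be tied to that of C2 although it cannot bias reactions at C2 in a predictable way. The key step uses the array O–C1'(–C2)–C2'–C3'=C4'. Read backwards, C1' is the α-carbon of a lactone enolate whose carbonyl carbon is the future C2, C4' is the carbinol carbon of that lactone, and C2' and C3' are a vinyl group on it. A (3,3) shift therefore carries the configuration of a simple secondary carbinol over to C1'.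

## Logic of the disconnections

**27 to 26.** The C4'–OCH3 bond is cut. A trans ether/hydroxyl pair on neighbouring carbons is what an anti epoxide opening leaves, so the cut removes one stereocentre and the last carbon that is not in a purchased piece. The forward step must open the C3'–C4' epoxide of 26 at C4' and not at C3'. Chelation of a Lewis acid between the C1' hydroxyl and the epoxide oxygen, and the trans-diaxial rule, point the same way.

**26 to 25.** Both C–O bonds of the oxirane are cut, which leaves the C3'=C4' alkene of 25. Two stereocentres are traded for a cis alkene, and the free homoallylic C1' hydroxyl is the handle for face selection. The forward step must deliver oxygen syn to that hydroxyl and needs it unprotected.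

**25 to 23 (through 24).** Only bonds to heteroatom groups change: the O–Si bond at C1' (24), then the C–H bonds of the C3 hydroxymethyl group and the O–H of the chain, which go back to the C3 methyl ester and the benzoate of 23. C3 is thereby at the acid oxidation level, where a rearrangement can reach it, and the chain alcohol sits in a group that the same hydride reagent removes. The forward step needs reduction to outrun enolisation at C3.

**23 to 21 (through 22).** The C3–C3a bond is cut and C3a is reconnected to the ester carbon, the reverse of a 1,2-aryl shift; ring B grows to the pyranone ring of 21. A 2-substituted chroman-4-one can be assembled from a methyl ketone and an acyl donor, and the shift turns its single stereocentre C2 into the trans C2/C3 pair. The forward step must oxidise C3 (as the enol ether) in preference to the ring C alkene and must leave C2 alone.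

**21 to 19 (through 20).** The C2–H bond is cut, which gives 19 with C2 trigonal. The stereocentre that C1' cannot control is handed to a chiral catalyst. The forward step needs 1,4-selectivity, one face of C2, and no reduction of the ring C alkene.

**19 to 11 and 16 (through 18 and 17).** The O1–C2 bond is cut (cyclodehydration), then the C2–C3 bond of the pyranone, which is the bond between the carboxyl carbon of 11 and the acetyl methyl carbon of 16. The carboxyl carbon of 11 becomes C2 without change of oxidation level, and rings A and C arrive as two pieces. The forward steps need C-acylation of a ketone enolate by a hindered acid chloride and an acid-catalysed dehydration that spares the tertiary silyl ether.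

**16 to 12, 13 and 14 (through 15).** The aryl C5–CH2 bond is cut (cross-coupling of 13 with the borane 15 from 14), then the C5–Br bond (bromination of 12). The purchased ring A piece lacks the chain, and this adds it in two operations. The forward steps need bromination para to the phenol only and a coupling that tolerates free phenol and ketone.

**11 to 8 (through 10 and 9).** The C1'–C2' bond is cut and C4' is reconnected to the carboxyl oxygen, the reverse of a (3,3) shift. The quaternary centre is exchanged for a secondary allylic carbinol in a lactone, a stereocentre that a ketone reduction can set. The forward step needs clean formation of the ketene acetal and enough heat for a boat transition state.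

**8 to 6 (through 7).** The lactone acyl–oxygen bond is cut (hydroxy ester 7), then the carbinol C–H bond (ketone 6). The future C1' is reduced to the face selection of an enone reduction, and the C3 centre inherited from 1 serves as an internal reference that makes a wrong C6 epimer separable. The forward step needs reagent control at the ketone.

**6 to 1 and 5 (through 4, 3, 2).** The ketone–vinyl bond is cut (5 plus amide 4), then the O–Si bond (3), then the amide C–N bond with reconnection of the C2 oxygen to that carbonyl (lactone 2), then the ester O–CH3 bond (1). All carbons of the precursor come from a chiral-pool lactone acid and a vinyl nucleophile. The forward steps need the lactone to acylate faster than the ester, and the amide to react faster than the ester.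

## Other disconnections considered

**Alternative 1:** The cut removes O1–C2 and C2–C3 together. It leaves a ring A phenol that carries the future C3 as a sulfonyl-substituted benzylic carbon, A2, and a one-carbon ylide precursor, the sulfonium salt A3.
- Forward key step: base strips sulfinate from A2, the ortho-quinone methide takes up the amide-stabilised ylide from A3 at its exocyclic carbon, and the phenoxide closes on the ylide carbon with loss of the sulfide. This should give the trans amide A1.
- In its favour: ring B and the C2/C3 relation come in one operation, ring A arrives with its chain, and no oxidant is needed. The two arms of ring C would later be added to the amide carbonyl as two different nucleophiles, so they are told apart by order of addition and not by a remote difference.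
- Against it here: the dimethylsulfonium ylide is achiral, so A1 would be racemic unless a chiral sulfide or catalyst is found for this alkyl-substituted quinone methide, which can also tautomerise to a vinylphenol. C1' would then rest on 1,2-induction from C2 in a ketone addition, where chelation through O1 and the Felkin preference need not agree. Ring C would still cost two additions and a ring-closing metathesis.
- Comparison: for ring B the alternative is the better on step economy (one step against steps 10 to 13). Mechanistically it is stepwise and ionic, with the trans outcome set in the closing SN2 step, against a concerted shift. Structurally the chosen plan fixes C1' with certainty and leaves C2 to a catalyst, whereas this alternative leaves both the absolute sense of ring B and the configuration of C1' open. Overall length is about equal.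

**Alternative 2:** The cut runs through C1'–C2' and C5'–C6', a (4+2) retron in which C1' and C6' belong to an exocyclic alkene.
- Forward key step: the methylidene dioxolanone A4 and buta-1,3-diene A5 combine on heating, on the face of A4 away from the tert-butyl group, to give the spiro adduct A6. Hydrolysis would give the hydroxy acid A7, and its silylation gives 11, so everything after step 7 is shared.
- In its favour: C1' comes from a chiral-pool auxiliary in one intermolecular step, the alkene lands at C3'=C4' by construction, and no cryogenic or organometallic step is needed. Acid 11 would be reached in about six operations against seven, so on step count to 11 it is the equal or slightly the better, and it is the natural reserve for step 7.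
- Against it here: it needs the less common enantiomer of the hydroxy acid. A4 is made by radical bromination and elimination and polymerises easily. The unactivated diene asks for a sealed vessel and long heating. The face selectivity rests on a 1,3-relationship across the dioxolanone ring, which should be high but is not enforced, whereas the sigmatropic route transfers chirality through a geometry that has no alternative.
- Comparison: both form the bond at C1' in a concerted pericyclic step, and both deliver the same acid.

**Alternative 3:** Ring A is cut at C6–C7, C4–C5 and C3a–C4. This leaves a dihydrofuran that already carries C2, C3 and ring C and bears a Fischer carbene at the future C7, A8, together with the alkyne A9; carbon monoxide supplies C4.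
- Forward key step: heating A8 with A9 inserts the alkyne with its substituted carbon next to the carbonyl-derived carbon and closes ring A to the hydroquinone monoether A10.
- In its favour: the substitution pattern of ring A follows from the annulation, so no bromination or cross-coupling on the arene is needed. On regiocontrol of the side chain it is the equal of, or better than, steps 8 and 9. The union is convergent and late.
- Against it here: A10 carries a hydroxyl at C4 that 27 lacks, so a triflation and a reduction at a hindered phenol must follow. The carbene is a stoichiometric chromium reagent. A8 presupposes a trans-4,5-disubstituted dihydrofuran with C2, C3 and C1' already correct, so the real problem is moved into the synthesis of A8 and not solved. The ring C alkene is a second π-partner for the carbene at the annulation temperature.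
- Comparison: it is longer by at least the deoxygenation and the carbene synthesis. Its key step forms three bonds but no stereocentre, and it gives no answer to C1'.

Key step: step 7

Remarks on the chemistry (TBS = tert-butyldimethylsilyl):
- Check of the structures: the descriptors were re-derived from the SMILES and agree along the line (6S) in 8, (1S) in 11, (1'S) in 27. The trans ester 23 is (2S,3S) and becomes (2S,3R) on reduction only through a change of priorities.
- Design of the precursor: the (S)-enantiomer of acid 1 is used, so 8 is the single (3S,6S) diastereomer. C3 is erased in step 7, but while it exists a wrong C6 epimer is a diastereomer and can be removed. With an undefined C3 it could not.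
- The purchased acetophenone 12 lacks the C5 side chain; steps 8 and 9 add it.
- Assumption: in step 12 the ligand antipode meant is the one that sends hydride to the Re face of C2 of 19. It is written as (S)-DTBM-SEGPHOS and would be exchanged for its mirror image if a model 2-alkylchromone showed the opposite sense.
- Assumption: allyl benzoate 14 is taken as purchasable.

## Route

Step 1
Reactants: 1 (2S)-5-oxooxolane-2-carboxylic acid
Product: 2 methyl (2S)-5-oxooxolane-2-carboxylate
Conditions: MeI, KHCO3, DMF, rt
Reagents that add atoms: iodomethane, CI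
Why: Carboxylate O-alkylation (SN2 on iodomethane) with a base too weak to open the lactone or to epimerise C2; this ester carbon later becomes the lactone carbonyl of 8.

Step 2
Reactants: 2 methyl (2S)-5-oxooxolane-2-carboxylate
Product: 3 methyl (2S)-2-hydroxy-5-[methoxy(methyl)amino]-5-oxopentanoate
Conditions: MeNH(OMe)·HCl (1.5 equiv), AlMe3 (1.5 equiv), CH2Cl2, 0 °C; aq. Rochelle salt
Reagents that add atoms: N,O-dimethylhydroxylamine hydrochloride, CNOC.Cl
Why: Weinreb aminolysis of a lactone by an aluminium amide; the γ-lactone is the better acylating agent and the methyl ester is shielded by branching at C2, so a small excess at 0 °C should open only the ring. The hydroxy amide is silylated at once because it can relactonise.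

Step 3
Reactants: 3 methyl (2S)-2-hydroxy-5-[methoxy(methyl)amino]-5-oxopentanoate
Product: 4 methyl (2S)-2-[(tert-butyldimethylsilyl)oxy]-5-[methoxy(methyl)amino]-5-oxopentanoate
Conditions: TBSCl, imidazole, DMF, rt
Reagents that add atoms: tert-butyldimethylsilyl chloride, CC(C)(C)[Si](C)(C)Cl
Why: Standard O-silylation of a secondary α-hydroxy ester; the ether blocks relactonisation, survives the base of step 7, and its oxygen becomes the C1' oxygen.

Step 4
Reactants: 4 methyl (2S)-2-[(tert-butyldimethylsilyl)oxy]-5-[methoxy(methyl)amino]-5-oxopentanoate; 5 vinylmagnesium bromide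
Product: 6 methyl (2S)-2-[(tert-butyldimethylsilyl)oxy]-5-oxohept-6-enoate
Conditions: 5 (1.3 equiv), THF, −78 → −20 °C; inverse quench into cold 1 M HCl
Reagents that add atoms: none
Why: Weinreb ketone synthesis; the chelated tetrahedral adduct stops at the ketone stage and the hindered α-silyloxy ester reacts more slowly than the amide at low temperature. The cold acidic inverse quench keeps the liberated amine from adding to the enone.

Step 5
Reactants: 6 methyl (2S)-2-[(tert-butyldimethylsilyl)oxy]-5-oxohept-6-enoate
Product: 7 methyl (2S,5S)-2-[(tert-butyldimethylsilyl)oxy]-5-hydroxyhept-6-enoate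
Conditions: (R)-2-methyl-CBS-oxazaborolidine (20 mol%), catecholborane, toluene, −78 °C; MeOH
Reagents that add atoms: none
Why: Corey–Bakshi–Shibata reduction of an enone; the vinyl group takes the place of the large substituent, so the (R)-catalyst should deliver hydride to the face that gives the (5S)-carbinol, and 1,2-reduction outruns hydroboration at −78 °C. C2 is untouched, so any (5R) material is a diastereomer that is removed after step 6.

Step 6
Reactants: 7 methyl (2S,5S)-2-[(tert-butyldimethylsilyl)oxy]-5-hydroxyhept-6-enoate
Product: 8 (3S,6S)-3-[(tert-butyldimethylsilyl)oxy]-6-ethenyloxan-2-one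
Conditions: TsOH·H2O (5 mol%), CH2Cl2, rt; chromatography
Reagents that add atoms: none
Why: Acid-catalysed transesterification (6-exo-trig lactonisation) with loss of methanol touches no stereocentre. Chromatography should separate the cis lactone 8 from its trans (3S,6R) epimer, which raises the purity at C6 before it is transferred.

Step 7
Reactants: 8 (3S,6S)-3-[(tert-butyldimethylsilyl)oxy]-6-ethenyloxan-2-one
Product: 11 (1S)-1-[(tert-butyldimethylsilyl)oxy]cyclohex-3-ene-1-carboxylic acid, via silyl ketene acetal 9 (not isolated), via trimethylsilyl ester 10 (not isolated)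
Conditions: LiN(SiMe3)2 (1.2 equiv), Me3SiCl, Et3N, THF, −78 °C → rt; toluene, 100 °C; then 1 M HCl, THF, 0 °C
Reagents that add atoms: chlorotrimethylsilane, C[Si](C)(C)Cl (held in 9 and 10, gone from 11)
Why: Deprotonation at C3 with Me3SiCl present traps the lactone enolate as the cyclic silyl ketene acetal 9, whose C2=C3 geometry is fixed by the ring, so the C3 centre of 8 no longer matters. On heating, 9 undergoes a concerted (3,3) sigmatropic shift, an Ireland–Claisen rearrangement whose closest known type is the rearrangement of alkenyl lactone silyl ketene acetals to cycloalkene carboxylic acids: the vinyl terminus bonds to C3 (C1'–C2'), the C6–O1 bond (C4'–O) breaks and the double bond moves to C3'=C4'. Ring C closes as this new σ bond spans the 1,4-positions of the lactone: O1 and the carbonyl carbon leave the ring, the two vinyl carbons enter it, and a six-membered carbocycle replaces the six-membered lactone. The closure is pericyclic through a boat, bicyclo[2.2.2]-like transition state, the only geometry in which the vinyl group reaches C3. The new stereocentre C1' is controlled by C6 alone: the vinyl group can bond to C3 only on the lactone face it occupies, so (6S) is transferred suprafacially to (1S), and the same geometry makes the ring alkene cis. The step needs O-silylation over C-silylation and rearrangement over hydrolysis or self-condensation; the internal quench, the absence of a β-leaving group and a strictly anhydrous thermal stage secure this. Dilute cold acid cleaves only the silyl ester 10, and the tertiary silyl ether of 11 stays.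

Step 8
Reactants: 12 1-(2-hydroxy-3-methoxyphenyl)ethanone
Product: 13 1-(5-bromo-2-hydroxy-3-methoxyphenyl)ethanone
Conditions: NBS (1.0 equiv), MeCN, 0 °C → rt
Reagents that add atoms: N-bromosuccinimide, O=C1CCC(=O)N1Br
Why: Electrophilic aromatic bromination; C5 is para to the phenol, the strongest donor, and meta to the acetyl group, so one regioisomer is expected.

Step 9
Reactants: 13 1-(5-bromo-2-hydroxy-3-methoxyphenyl)ethanone; 14 prop-2-en-1-yl benzoate
Product: 16 3-(3-acetyl-4-hydroxy-5-methoxyphenyl)propyl benzoate, via alkylborane 15 (not isolated)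
Conditions: 14, 9-BBN, THF, 0 °C → rt; then 13, [1,1'-bis(diphenylphosphino)ferrocene]PdCl2 (5 mol%), 3 M aq. K3PO4, DMF, 50 °C
Reagents that add atoms: 9-borabicyclo[3.3.1]nonane, B1C2CCCC1CCC2 (held in 15 only)
Why: Anti-Markovnikov hydroboration of the allyl ester, then B-alkyl Suzuki–Miyaura coupling; the aryl ketone, the phenol (as phenoxide) and the benzoate tolerate the phosphate base. The benzoate has no α-hydrogen, survives the acidic steps 11 and 13, and is removed by the hydride of step 14.

Step 10
Reactants: 11 (1S)-1-[(tert-butyldimethylsilyl)oxy]cyclohex-3-ene-1-carboxylic acid; 16 3-(3-acetyl-4-hydroxy-5-methoxyphenyl)propyl benzoate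
Product: 18 3-[3-(3-{(1S)-1-[(tert-butyldimethylsilyl)oxy]cyclohex-3-en-1-yl}-3-oxopropanoyl)-4-hydroxy-5-methoxyphenyl]propyl benzoate, via acid chloride 17 (not isolated)
Conditions: 11, (COCl)2, cat. DMF, CH2Cl2, 0 °C → rt, evaporate; 16 (1.2 equiv), LiN(SiMe3)2 (3.6 equiv), THF, −78 °C; add 17, −78 → −30 °C; aq. NH4Cl
Reagents that add atoms: oxalyl chloride, O=C(Cl)C(=O)Cl (its chlorine is held in 17 only)
Why: C-acylation of the dilithio phenoxide-enolate of an ortho-hydroxyacetophenone by an acid chloride, the one-flask form of the Baker–Venkataraman sequence; the third equivalent of base takes up the acidic 1,3-diketone, and any O-acylated phenol is funnelled to the same diketone by acyl transfer. Acid chloride 17 has no α-hydrogen, so neither ketene formation nor epimerisation can occur.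

Step 11
Reactants: 18 3-[3-(3-{(1S)-1-[(tert-butyldimethylsilyl)oxy]cyclohex-3-en-1-yl}-3-oxopropanoyl)-4-hydroxy-5-methoxyphenyl]propyl benzoate
Product: 19 3-(2-{(1S)-1-[(tert-butyldimethylsilyl)oxy]cyclohex-3-en-1-yl}-8-methoxy-4-oxo-4H-chromen-6-yl)propyl benzoate
Conditions: TsOH·H2O (10 mol%), toluene, 4 Å MS, 80 °C
Reagents that add atoms: none
Why: Acid-catalysed cyclodehydration of an ortho-hydroxyaryl 1,3-diketone (6-exo-trig hemiketal formation, then loss of water) gives the chromone. The tertiary silyl ether and the isolated alkene should tolerate catalytic sulfonic acid in a non-nucleophilic solvent.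

Step 12
Reactants: 19 3-(2-{(1S)-1-[(tert-butyldimethylsilyl)oxy]cyclohex-3-en-1-yl}-8-methoxy-4-oxo-4H-chromen-6-yl)propyl benzoate
Product: 21 3-[(2S)-2-{(1S)-1-[(tert-butyldimethylsilyl)oxy]cyclohex-3-en-1-yl}-8-methoxy-4-oxo-3,4-dihydro-2H-chromen-6-yl]propyl benzoate, via silyl enol ether 20 (not isolated)
Conditions: Cu(OAc)2·H2O (5 mol%), (S)-DTBM-SEGPHOS (5.5 mol%), (EtO)2MeSiH, toluene, 0 °C → rt; then 1 M HCl, THF, 0 °C
Reagents that add atoms: diethoxy(methyl)silane, CCO[SiH](C)OCC (held in 20 only)
Why: Copper hydride-catalysed asymmetric conjugate reduction of a chromone; the ligand-bound monovalent copper hydride adds hydrogen to one face of C2 (the Re face is needed for 2S), since C1' with its two nearly identical arms gives no bias of its own. The enolate is held as silyl enol ether 20, which guards C4 against 1,2-reduction and C2 against retro-oxa-Michael opening until the cold acidic work-up. The isolated ring C alkene is inert to copper hydride.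

Step 13
Reactants: 21 3-[(2S)-2-{(1S)-1-[(tert-butyldimethylsilyl)oxy]cyclohex-3-en-1-yl}-8-methoxy-4-oxo-3,4-dihydro-2H-chromen-6-yl]propyl benzoate
Product: 23 methyl (2S,3S)-5-[3-(benzoyloxy)propyl]-2-{(1S)-1-[(tert-butyldimethylsilyl)oxy]cyclohex-3-en-1-yl}-7-methoxy-2,3-dihydro-1-benzofuran-3-carboxylate, via methyl enol ether 22 (not isolated)
Conditions: PhI(OAc)2 (1.1 equiv), TsOH·H2O (1.2 equiv), HC(OMe)3/MeOH, 0 °C → rt; aq. NaHCO3
Reagents that add atoms: trimethyl orthoformate, COC(OC)OC; methanol, CO; water, O
Why: Oxidative 1,2-aryl shift, the ring contraction of a chroman-4-one by trivalent iodine: enol ether 22 is iodinated at C3 trans to the bulky C2 group, methanol adds at C4, and ring carbon C4a migrates from C4 to C3 anti to the departing iodobenzene; the dimethoxycarbenium ion is then taken up by water to give the ester. The shift makes the C3–C3a bond, places the ester trans to the C2 substituent (also the thermodynamic arrangement at the epimerisable C3) and leaves C2 untouched. The enol ether is far more nucleophilic than the isolated ring C alkene, so a slight excess of oxidant should spare the alkene.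

Step 14
Reactants: 23 methyl (2S,3S)-5-[3-(benzoyloxy)propyl]-2-{(1S)-1-[(tert-butyldimethylsilyl)oxy]cyclohex-3-en-1-yl}-7-methoxy-2,3-dihydro-1-benzofuran-3-carboxylate
Product: 24 3-[(2S,3R)-2-{(1S)-1-[(tert-butyldimethylsilyl)oxy]cyclohex-3-en-1-yl}-3-(hydroxymethyl)-7-methoxy-2,3-dihydro-1-benzofuran-5-yl]propan-1-ol
Conditions: LiAlH4, THF, 0 °C → rt; aq. Rochelle salt
Reagents that add atoms: none
Why: Hydride reduction of both esters: the C3 ester gives the hydroxymethyl group and the benzoate gives the chain alcohol. Reduction is faster than enolisation, so C3 is retained (the descriptor changes to R by priority only), and the silyl ether and alkene are untouched.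

Step 15
Reactants: 24 3-[(2S,3R)-2-{(1S)-1-[(tert-butyldimethylsilyl)oxy]cyclohex-3-en-1-yl}-3-(hydroxymethyl)-7-methoxy-2,3-dihydro-1-benzofuran-5-yl]propan-1-ol
Product: 25 (1S)-1-[(2S,3R)-3-(hydroxymethyl)-5-(3-hydroxypropyl)-7-methoxy-2,3-dihydro-1-benzofuran-2-yl]cyclohex-3-en-1-ol
Conditions: Bu4NF, THF, 50 °C
Reagents that add atoms: none
Why: Fluoride-induced Si–O cleavage; the hindered tertiary silyl ether needs warming, and nothing else in 24 is sensitive to fluoride or mild base.

Step 16
Reactants: 25 (1S)-1-[(2S,3R)-3-(hydroxymethyl)-5-(3-hydroxypropyl)-7-methoxy-2,3-dihydro-1-benzofuran-2-yl]cyclohex-3-en-1-ol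
Product: 26 (1S,3S,6R)-3-[(2S,3R)-3-(hydroxymethyl)-5-(3-hydroxypropyl)-7-methoxy-2,3-dihydro-1-benzofuran-2-yl]-7-oxabicyclo[4.1.0]heptan-3-ol
Conditions: VO(acac)2 (5 mol%), t-BuOOH, CH2Cl2, 0 °C → rt
Reagents that add atoms: tert-butyl hydroperoxide, CC(C)(C)OO
Why: Hydroxyl-directed epoxidation; the vanadate ester of the homoallylic C1' hydroxyl delivers the peroxide oxygen to the alkene face syn to that hydroxyl, which sets both epoxide carbons. The primary alcohols are too remote to direct, and the arene is not attacked by this reagent.

Step 17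
Reactants: 26 (1S,3S,6R)-3-[(2S,3R)-3-(hydroxymethyl)-5-(3-hydroxypropyl)-7-methoxy-2,3-dihydro-1-benzofuran-2-yl]-7-oxabicyclo[4.1.0]heptan-3-ol
Product: 27 (1S,3S,4S)-1-[(2S,3R)-3-(hydroxymethyl)-5-(3-hydroxypropyl)-7-methoxy-2,3-dihydro-1-benzofuran-2-yl]-4-methoxycyclohexane-1,3-diol
Conditions: Eu(OTf)3 (10 mol%), MeOH, rt → 40 °C
Reagents that add atoms: methanol, CO
Why: Lewis acid-catalysed methanolysis of a 3,4-epoxy alcohol; the lanthanide bridges the syn C1' hydroxyl and the epoxide oxygen, and methanol attacks the distal carbon C4' from the opposite face with inversion. This is also the trans-diaxial (Fürst–Plattner) opening of the half-chair that keeps the large C2 substituent equatorial, and it gives 4'-OMe trans to 3'-OH with 3'-OH cis to 1'-OH. The syn C1' hydroxyl cannot open the epoxide itself because it cannot reach the backside.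

## Compound list

1 | (2S)-5-oxooxolane-2-carboxylic acid | OC(=O)[C@@H]1CCC(=O)O1 | starting material
2 | methyl (2S)-5-oxooxolane-2-carboxylate | COC(=O)[C@@H]1CCC(=O)O1 | intermediate
3 | methyl (2S)-2-hydroxy-5-[methoxy(methyl)amino]-5-oxopentanoate | COC(=O)[C@@H](O)CCC(=O)N(C)OC | intermediate
4 | methyl (2S)-2-[(tert-butyldimethylsilyl)oxy]-5-[methoxy(methyl)amino]-5-oxopentanoate | COC(=O)[C@@H](O[Si](C)(C)C(C)(C)C)CCC(=O)N(C)OC | intermediate
5 | vinylmagnesium bromide | C=C[Mg]Br | starting material
6 | methyl (2S)-2-[(tert-butyldimethylsilyl)oxy]-5-oxohept-6-enoate | COC(=O)[C@@H](O[Si](C)(C)C(C)(C)C)CCC(=O)C=C | intermediate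
7 | methyl (2S,5S)-2-[(tert-butyldimethylsilyl)oxy]-5-hydroxyhept-6-enoate | COC(=O)[C@@H](O[Si](C)(C)C(C)(C)C)CC[C@H](O)C=C | intermediate
8 | (3S,6S)-3-[(tert-butyldimethylsilyl)oxy]-6-ethenyloxan-2-one | C=C[C@@H]1CC[C@H](O[Si](C)(C)C(C)(C)C)C(=O)O1 | intermediate
9 | (2S)-5-[(tert-butyldimethylsilyl)oxy]-2-ethenyl-6-[(trimethylsilyl)oxy]-3,4-dihydro-2H-pyran | C=C[C@@H]1CCC(O[Si](C)(C)C(C)(C)C)=C(O[Si](C)(C)C)O1 | intermediate (not isolated)
10 | trimethylsilyl (1S)-1-[(tert-butyldimethylsilyl)oxy]cyclohex-3-ene-1-carboxylate | C[Si](C)(C)OC(=O)[C@]1(O[Si](C)(C)C(C)(C)C)CCC=CC1 | intermediate (not isolated)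
11 | (1S)-1-[(tert-butyldimethylsilyl)oxy]cyclohex-3-ene-1-carboxylic acid | OC(=O)[C@]1(O[Si](C)(C)C(C)(C)C)CCC=CC1 | intermediate
12 | 1-(2-hydroxy-3-methoxyphenyl)ethanone | CC(=O)c1cccc(OC)c1O | starting material
13 | 1-(5-bromo-2-hydroxy-3-methoxyphenyl)ethanone | CC(=O)c1cc(Br)cc(OC)c1O | intermediate
14 | prop-2-en-1-yl benzoate | C=CCOC(=O)c1ccccc1 | starting material
15 | 3-(9-borabicyclo[3.3.1]nonan-9-yl)propyl benzoate | O=C(OCCCB1C2CCCC1CCC2)c1ccccc1 | intermediate (not isolated)
16 | 3-(3-acetyl-4-hydroxy-5-methoxyphenyl)propyl benzoate | CC(=O)c1cc(CCCOC(=O)c2ccccc2)cc(OC)c1O | intermediate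
17 | (1S)-1-[(tert-butyldimethylsilyl)oxy]cyclohex-3-ene-1-carbonyl chloride | ClC(=O)[C@]1(O[Si](C)(C)C(C)(C)C)CCC=CC1 | intermediate (not isolated)
18 | 3-[3-(3-{(1S)-1-[(tert-butyldimethylsilyl)oxy]cyclohex-3-en-1-yl}-3-oxopropanoyl)-4-hydroxy-5-methoxyphenyl]propyl benzoate | COc1cc(CCCOC(=O)c2ccccc2)cc(C(=O)CC(=O)[C@]2(O[Si](C)(C)C(C)(C)C)CCC=CC2)c1O | intermediate
19 | 3-(2-{(1S)-1-[(tert-butyldimethylsilyl)oxy]cyclohex-3-en-1-yl}-8-methoxy-4-oxo-4H-chromen-6-yl)propyl benzoate | COc1cc(CCCOC(=O)c2ccccc2)cc2c1OC(=CC2=O)[C@]1(O[Si](C)(C)C(C)(C)C)CCC=CC1 | intermediate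
20 | 3-[(2S)-2-{(1S)-1-[(tert-butyldimethylsilyl)oxy]cyclohex-3-en-1-yl}-4-{[diethoxy(methyl)silyl]oxy}-8-methoxy-2H-chromen-6-yl]propyl benzoate | COc1cc(CCCOC(=O)c2ccccc2)cc2c1O[C@@H](C=C2O[Si](C)(OCC)OCC)[C@]1(O[Si](C)(C)C(C)(C)C)CCC=CC1 | intermediate (not isolated)
21 | 3-[(2S)-2-{(1S)-1-[(tert-butyldimethylsilyl)oxy]cyclohex-3-en-1-yl}-8-methoxy-4-oxo-3,4-dihydro-2H-chromen-6-yl]propyl benzoate | COc1cc(CCCOC(=O)c2ccccc2)cc2c1O[C@@H](CC2=O)[C@]1(O[Si](C)(C)C(C)(C)C)CCC=CC1 | intermediate
22 | 3-[(2S)-2-{(1S)-1-[(tert-butyldimethylsilyl)oxy]cyclohex-3-en-1-yl}-4,8-dimethoxy-2H-chromen-6-yl]propyl benzoate | COc1cc(CCCOC(=O)c2ccccc2)cc2c1O[C@@H](C=C2OC)[C@]1(O[Si](C)(C)C(C)(C)C)CCC=CC1 | intermediate (not isolated)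
23 | methyl (2S,3S)-5-[3-(benzoyloxy)propyl]-2-{(1S)-1-[(tert-butyldimethylsilyl)oxy]cyclohex-3-en-1-yl}-7-methoxy-2,3-dihydro-1-benzofuran-3-carboxylate | COc1cc(CCCOC(=O)c2ccccc2)cc2c1O[C@H]([C@]1(O[Si](C)(C)C(C)(C)C)CCC=CC1)[C@H]2C(=O)OC | intermediate
24 | 3-[(2S,3R)-2-{(1S)-1-[(tert-butyldimethylsilyl)oxy]cyclohex-3-en-1-yl}-3-(hydroxymethyl)-7-methoxy-2,3-dihydro-1-benzofuran-5-yl]propan-1-ol | COc1cc(CCCO)cc2c1O[C@H]([C@]1(O[Si](C)(C)C(C)(C)C)CCC=CC1)[C@H]2CO | intermediate
25 | (1S)-1-[(2S,3R)-3-(hydroxymethyl)-5-(3-hydroxypropyl)-7-methoxy-2,3-dihydro-1-benzofuran-2-yl]cyclohex-3-en-1-ol | COc1cc(CCCO)cc2c1O[C@H]([C@]1(O)CCC=CC1)[C@H]2CO | intermediate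
26 | (1S,3S,6R)-3-[(2S,3R)-3-(hydroxymethyl)-5-(3-hydroxypropyl)-7-methoxy-2,3-dihydro-1-benzofuran-2-yl]-7-oxabicyclo[4.1.0]heptan-3-ol | COc1cc(CCCO)cc2c1O[C@H]([C@]1(O)CC[C@H]3O[C@H]3C1)[C@H]2CO | intermediate
27 | (1S,3S,4S)-1-[(2S,3R)-3-(hydroxymethyl)-5-(3-hydroxypropyl)-7-methoxy-2,3-dihydro-1-benzofuran-2-yl]-4-methoxycyclohexane-1,3-diol | COc1cc(CCCO)cc2c1O[C@H]([C@]1(O)CC[C@H](OC)[C@@H](O)C1)[C@H]2CO | target

## Step count and least certain steps

Total: 17 steps. Longest linear sequence: 15 steps (steps 1 to 7 and 10 to 17); steps 8 and 9 are the two-step side branch to 16.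

**Step 7 (key step).** The most likely failure is consumption of the silyl ketene acetal by proton transfer or hydrolysis before the strained boat geometry is reached, since the shift needs about 100 °C while the ketene acetal is sensitive to moisture and acid. Incomplete enolisation of the hindered α-silyloxy lactone is a second risk. The fallback replaces the sigmatropic shift by a cycloaddition. It does not branch from a numbered intermediate: it replaces 1 to 10, sets out from purchased (R)-lactic acid, and comes back at 11. (R)-Lactic acid and pivalaldehyde (TsOH, pentane, water separator) should give (2R,5R)-2-tert-butyl-5-methyl-1,3-dioxolan-4-one F1. Radical bromination (NBS, AIBN) gives (2S)-5-bromo-2-tert-butyl-5-methyl-1,3-dioxolan-4-one F2 (the descriptor changes by priority only). DBU removes HBr to give (2R)-2-tert-butyl-5-methylidene-1,3-dioxolan-4-one F3. Buta-1,3-diene in toluene at about 110 °C in a sealed vessel should add anti to the tert-butyl group and give (2R,5S)-2-tert-butyl-1,3-dioxaspiro[4.5]dec-7-en-4-one F4. LiOH in aqueous THF gives (1S)-1-hydroxycyclohex-3-ene-1-carboxylic acid F5. TBSOTf and 2,6-lutidine give tert-butyldimethylsilyl (1S)-1-[(tert-butyldimethylsilyl)oxy]cyclohex-3-ene-1-carboxylate F6, and K2CO3 in methanol frees acid 11.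

**Step 12.** The most likely failure is poor facial discrimination in hydride delivery at the crowded C2, which has a quaternary neighbour, or 1,2-reduction at C4 if the enolate is protonated in the flask. The fallback sets C2 by C–O instead of C–H bond formation, sets out from 11 and 16, and comes back at 21. Acid 11 is methylated (MeI, K2CO3, DMF) to methyl (1S)-1-[(tert-butyldimethylsilyl)oxy]cyclohex-3-ene-1-carboxylate F7 and reduced with i-Bu2AlH at −78 °C to (1S)-1-[(tert-butyldimethylsilyl)oxy]cyclohex-3-ene-1-carbaldehyde F8. The dilithio derivative of 16 (LiN(SiMe3)2, 2.1 equiv, THF, −78 °C) adds to F8 to give the aldol 3-[3-(3-{(1S)-1-[(tert-butyldimethylsilyl)oxy]cyclohex-3-en-1-yl}-3-hydroxypropanoyl)-4-hydroxy-5-methoxyphenyl]propyl benzoate F9. Catalytic TsOH in warm toluene dehydrates it to the (E)-enone 3-[3-((2E)-3-{(1S)-1-[(tert-butyldimethylsilyl)oxy]cyclohex-3-en-1-yl}prop-2-enoyl)-4-hydroxy-5-methoxyphenyl]propyl benzoate F10. A cinchona-derived bifunctional thiourea (quinine or quinidine series, as the required face demands) then catalyses the 6-endo-trig oxa-Michael closure to 21.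

**Step 13.** The most likely failures are attack of the iodane on the ring C alkene, loss of iodobenzene together with the C2 hydrogen (which leads back to chromone 19), and acid-induced loss of the tertiary silyl ether. The fallback is a Wolff ring contraction without an oxidant; it sets out from 21 and comes back at 23. Heating 21 with Me2NCH(OMe)2 should give the enaminone 3-[(2S)-2-{(1S)-1-[(tert-butyldimethylsilyl)oxy]cyclohex-3-en-1-yl}-3-[(dimethylamino)methylidene]-8-methoxy-4-oxo-3,4-dihydro-2H-chromen-6-yl]propyl benzoate F11. Methanesulfonyl azide transfers the diazo group with loss of the formamidine and gives the diazo ketone 3-[(2S)-2-{(1S)-1-[(tert-butyldimethylsilyl)oxy]cyclohex-3-en-1-yl}-3-diazo-8-methoxy-4-oxo-3,4-dihydro-2H-chromen-6-yl]propyl benzoate F12. Irradiation in methanol (aryl migration to the carbene carbon, ketene trapped by methanol) gives 23 together with its C3 epimer, methyl (2S,3R)-5-[3-(benzoyloxy)propyl]-2-{(1S)-1-[(tert-butyldimethylsilyl)oxy]cyclohex-3-en-1-yl}-7-methoxy-2,3-dihydro-1-benzofuran-3-carboxylate F13. DBU equilibrates F13 to the trans ester 23.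

**Step 5.** The most likely failure is weak differentiation of the vinyl and the alkyl arm by the oxazaborolidine, which erodes the configuration at C6 (the future C1'); hydroboration of the vinyl group is a second risk. The fallback uses an ynone in place of the enone and transfer hydrogenation in place of a borane; it sets out from 4 and comes back at 7. Lithium (trimethylsilyl)acetylide adds to 4 to give methyl (2S)-2-[(tert-butyldimethylsilyl)oxy]-5-oxo-7-(trimethylsilyl)hept-6-ynoate F14. Noyori transfer hydrogenation with RuCl[(S,S)-TsDPEN](p-cymene) in 2-propanol should give methyl (2S,5S)-2-[(tert-butyldimethylsilyl)oxy]-5-hydroxy-7-(trimethylsilyl)hept-6-ynoate F15. K2CO3 in methanol removes the C-silyl group to give methyl (2S,5S)-2-[(tert-butyldimethylsilyl)oxy]-5-hydroxyhept-6-ynoate F16. Semihydrogenation (H2, Pd/CaCO3 poisoned with Pb(OAc)2, quinoline) gives 7.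

## Further compounds

F1 | step 7 | (2R,5R)-2-tert-butyl-5-methyl-1,3-dioxolan-4-one | C[C@H]1O[C@@H](C(C)(C)C)OC1=O
F2 | step 7 | (2S)-5-bromo-2-tert-butyl-5-methyl-1,3-dioxolan-4-one | CC1(Br)O[C@@H](C(C)(C)C)OC1=O
F3 | step 7 | (2R)-2-tert-butyl-5-methylidene-1,3-dioxolan-4-one | C=C1O[C@@H](C(C)(C)C)OC1=O
F4 | step 7 | (2R,5S)-2-tert-butyl-1,3-dioxaspiro[4.5]dec-7-en-4-one | O=C1[C@@]2(CCC=CC2)O[C@@H](C(C)(C)C)O1
F5 | step 7 | (1S)-1-hydroxycyclohex-3-ene-1-carboxylic acid | OC(=O)[C@]1(O)CCC=CC1
F6 | step 7 | tert-butyldimethylsilyl (1S)-1-[(tert-butyldimethylsilyl)oxy]cyclohex-3-ene-1-carboxylate | CC(C)(C)[Si](C)(C)OC(=O)[C@]1(O[Si](C)(C)C(C)(C)C)CCC=CC1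
F7 | step 12 | methyl (1S)-1-[(tert-butyldimethylsilyl)oxy]cyclohex-3-ene-1-carboxylate | COC(=O)[C@]1(O[Si](C)(C)C(C)(C)C)CCC=CC1
F8 | step 12 | (1S)-1-[(tert-butyldimethylsilyl)oxy]cyclohex-3-ene-1-carbaldehyde | O=C[C@]1(O[Si](C)(C)C(C)(C)C)CCC=CC1
F9 | step 12 | 3-[3-(3-{(1S)-1-[(tert-butyldimethylsilyl)oxy]cyclohex-3-en-1-yl}-3-hydroxypropanoyl)-4-hydroxy-5-methoxyphenyl]propyl benzoate | COc1cc(CCCOC(=O)c2ccccc2)cc(C(=O)CC(O)[C@]2(O[Si](C)(C)C(C)(C)C)CCC=CC2)c1O
F10 | step 12 | 3-[3-((2E)-3-{(1S)-1-[(tert-butyldimethylsilyl)oxy]cyclohex-3-en-1-yl}prop-2-enoyl)-4-hydroxy-5-methoxyphenyl]propyl benzoate | COc1cc(CCCOC(=O)c2ccccc2)cc(C(=O)/C=C/[C@]2(O[Si](C)(C)C(C)(C)C)CCC=CC2)c1O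
F11 | step 13 | 3-[(2S)-2-{(1S)-1-[(tert-butyldimethylsilyl)oxy]cyclohex-3-en-1-yl}-3-[(dimethylamino)methylidene]-8-methoxy-4-oxo-3,4-dihydro-2H-chromen-6-yl]propyl benzoate | COc1cc(CCCOC(=O)c2ccccc2)cc2c1O[C@@H](C(=CN(C)C)C2=O)[C@]1(O[Si](C)(C)C(C)(C)C)CCC=CC1
F12 | step 13 | 3-[(2S)-2-{(1S)-1-[(tert-butyldimethylsilyl)oxy]cyclohex-3-en-1-yl}-3-diazo-8-methoxy-4-oxo-3,4-dihydro-2H-chromen-6-yl]propyl benzoate | COc1cc(CCCOC(=O)c2ccccc2)cc2c1O[C@@H](C(=[N+]=[N-])C2=O)[C@]1(O[Si](C)(C)C(C)(C)C)CCC=CC1
F13 | step 13 | methyl (2S,3R)-5-[3-(benzoyloxy)propyl]-2-{(1S)-1-[(tert-butyldimethylsilyl)oxy]cyclohex-3-en-1-yl}-7-methoxy-2,3-dihydro-1-benzofuran-3-carboxylate | COc1cc(CCCOC(=O)c2ccccc2)cc2c1O[C@H]([C@]1(O[Si](C)(C)C(C)(C)C)CCC=CC1)[C@@H]2C(=O)OC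
F14 | step 5 | methyl (2S)-2-[(tert-butyldimethylsilyl)oxy]-5-oxo-7-(trimethylsilyl)hept-6-ynoate | COC(=O)[C@@H](O[Si](C)(C)C(C)(C)C)CCC(=O)C#C[Si](C)(C)C
F15 | step 5 | methyl (2S,5S)-2-[(tert-butyldimethylsilyl)oxy]-5-hydroxy-7-(trimethylsilyl)hept-6-ynoate | COC(=O)[C@@H](O[Si](C)(C)C(C)(C)C)CC[C@H](O)C#C[Si](C)(C)C
F16 | step 5 | methyl (2S,5S)-2-[(tert-butyldimethylsilyl)oxy]-5-hydroxyhept-6-ynoate | COC(=O)[C@@H](O[Si](C)(C)C(C)(C)C)CC[C@H](O)C#C
A1 | alternative 1 | (2S,3R)-3-{[(tert-butyldimethylsilyl)oxy]methyl}-5-{3-[(tert-butyldimethylsilyl)oxy]propyl}-N,7-dimethoxy-N-methyl-2,3-dihydro-1-benzofuran-2-carboxamide | COc1cc(CCCO[Si](C)(C)C(C)(C)C)cc2c1O[C@H](C(=O)N(C)OC)[C@H]2CO[Si](C)(C)C(C)(C)C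
A2 | alternative 1 | 2-{2-[(tert-butyldimethylsilyl)oxy]-1-(4-methylbenzenesulfonyl)ethyl}-4-{3-[(tert-butyldimethylsilyl)oxy]propyl}-6-methoxyphenol | COc1cc(CCCO[Si](C)(C)C(C)(C)C)cc(C(CO[Si](C)(C)C(C)(C)C)S(=O)(=O)c2ccc(C)cc2)c1O
A3 | alternative 1 | {2-[methoxy(methyl)amino]-2-oxoethyl}dimethylsulfonium bromide | C[S+](C)CC(=O)N(C)OC.[Br-]
A4 | alternative 2 | (2R)-2-tert-butyl-5-methylidene-1,3-dioxolan-4-one | C=C1O[C@@H](C(C)(C)C)OC1=O
A5 | alternative 2 | buta-1,3-diene | C=CC=C
A6 | alternative 2 | (2R,5S)-2-tert-butyl-1,3-dioxaspiro[4.5]dec-7-en-4-one | O=C1[C@@]2(CCC=CC2)O[C@@H](C(C)(C)C)O1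
A7 | alternative 2 | (1S)-1-hydroxycyclohex-3-ene-1-carboxylic acid | OC(=O)[C@]1(O)CCC=CC1
A8 | alternative 3 | pentacarbonyl[methoxy(4,5-dihydrofuran-2-yl)methylidene]chromium with trans 4-{[(tert-butyldimethylsilyl)oxy]methyl} and 5-{(1S)-1-[(triethylsilyl)oxy]cyclohex-3-en-1-yl} groups, configured as in A10 | COC(=[Cr](=C=O)(=C=O)(=C=O)(=C=O)=C=O)C1=C[C@H](CO[Si](C)(C)C(C)(C)C)[C@@H]([C@]2(O[Si](CC)(CC)CC)CCC=CC2)O1
A9 | alternative 3 | tert-butyldimethyl(pent-4-yn-1-yloxy)silane | C#CCCCO[Si](C)(C)C(C)(C)C
A10 | alternative 3 | (2S,3R)-3-{[(tert-butyldimethylsilyl)oxy]methyl}-5-{3-[(tert-butyldimethylsilyl)oxy]propyl}-7-methoxy-2-{(1S)-1-[(triethylsilyl)oxy]cyclohex-3-en-1-yl}-2,3-dihydro-1-benzofuran-4-ol | COc1cc(CCCO[Si](C)(C)C(C)(C)C)c(O)c2c1O[C@H]([C@]1(O[Si](CC)(CC)CC)CCC=CC1)[C@H]2CO[Si](C)(C)C(C)(C)C
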